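**Plan**
Retrosynthesis: (i) remove the three phenolic MOM ethers. (ii) Cut C3–C4 of ring C as a retro-hydroacylation, giving the achiral 2-(1-arylvinyloxy)benzaldehyde 11. (iii) Add HCl back across C2=C3 and cut O1–C2 (Mitsunobu), giving phenol 9 and chlorohydrin 6. (iv) Cut C2–C3 (ClCH2Li + aldehyde 5), the C5'–tert-prenyl bond (aromatic Claisen) and the C8–prenyl bond (C-alkylation).
Forward: ring-B aldehyde 5 (3 steps from 1) and ring-A phenol 9 (2 steps from 7) are joined at O1–C2. Ring C is the only ring built and closes in the penultimate step at C3–C4.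
Enabling feature: C3 is an unsubstituted CH2 between the aryl-ketone carbon C4 and C2, which carries O1 and ring B. Ring C is therefore the hydroacylation isomer of an O1–C2(=C3H2) enol ether on C8a, ortho to a formyl group on C4a. Full substitution at C2 sends Rh to C3, there is no allylic C–H to isomerise, and the C8 prenyl group buttresses O1 so that the vinyl group lies over the formyl C–H.
Stereochemistry: the single stereocentre C2 (S) is created in the ring closure by ligand-controlled hydride delivery to one face of C2=C3. All later conditions are base-free, so retro-oxa-Michael racemisation and 6-/8-prenyl scrambling are avoided.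

Key step: step 9

Assumption: the sense of induction of the ligand on this new substrate class cannot be predicted with certainty. The DTBM-SEGPHOS antipode that furnishes the (2S) product in a test run is the one used.

Step 1
Reactants: 1 4-hydroxy-2-methoxybenzaldehyde
Product: 2 2-methoxy-4-[(3-methylbut-2-en-1-yl)oxy]benzaldehyde
Conditions: prenyl bromide, K2CO3, DMF, rt
Reagents that add atoms: prenyl bromide (1-bromo-3-methylbut-2-ene), CC(C)=CCBr
Why: Williamson ether synthesis, in which the acidic para-formyl phenoxide is alkylated at oxygen by the primary allylic bromide (SN2) and no stereocentre is formed.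

Step 2
Reactants: 2 2-methoxy-4-[(3-methylbut-2-en-1-yl)oxy]benzaldehyde
Product: 4 4-hydroxy-2-methoxy-5-(2-methylbut-3-en-2-yl)benzaldehyde, via ortho-dienone 3 (not isolated)
Conditions: EtOH–H2O (4:1), sealed tube, 130 °C
Reagents that add atoms: none
Why: Water-accelerated aromatic Claisen rearrangement ([3,3]-sigmatropic, allyl inversion) should deliver the 1,1-dimethylallyl group to C5 rather than to C3, which is flanked by two oxygen substituents, and tautomerisation of dienone 3 restores the phenol, as known for licochalcone-type rings of this substitution pattern.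

Step 3
Reactants: 4 4-hydroxy-2-methoxy-5-(2-methylbut-3-en-2-yl)benzaldehyde
Product: 5 2-methoxy-4-(methoxymethoxy)-5-(2-methylbut-3-en-2-yl)benzaldehyde
Conditions: MOMCl, i-Pr2NEt, CH2Cl2, 0 °C to rt
Reagents that add atoms: chloromethyl methyl ether (MOMCl), COCCl
Why: Standard MOM protection (O-alkylation of a phenol) masks the acidic 4-OH against the carbenoid, the Mitsunobu betaine and the tert-butoxide that follow.

Step 4
Reactants: 5 2-methoxy-4-(methoxymethoxy)-5-(2-methylbut-3-en-2-yl)benzaldehyde
Product: 6 rac-2-chloro-1-[2-methoxy-4-(methoxymethoxy)-5-(2-methylbut-3-en-2-yl)phenyl]ethan-1-ol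
Conditions: ClCH2I, MeLi·LiBr, THF, −78 °C; then AcOH, −78 °C
Reagents that add atoms: chloroiodomethane, ClCI
Why: Addition of a lithium carbenoid (chloromethyllithium from I/Li exchange under Barbier conditions) to a non-enolisable aldehyde, with the cold acidic quench stopping the alkoxide before epoxide closure, and the carbinol centre is left racemic because it is erased in step 8.

Step 5
Reactants: 7 2,4,6-trihydroxybenzaldehyde
Product: 8 2,4,6-trihydroxy-3-(3-methylbut-2-en-1-yl)benzaldehyde
Conditions: prenyl bromide (1 equiv), KOH, H2O–MeOH, 0 °C to rt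
Reagents that add atoms: prenyl bromide (1-bromo-3-methylbut-2-ene), CC(C)=CCBr
Why: C-alkylation of the ambident acylphloroglucinol phenoxide in protic basic medium, where solvation shields oxygen and the two free ring positions are equivalent, so only one mono-C-prenyl isomer can form.

Step 6
Reactants: 8 2,4,6-trihydroxy-3-(3-methylbut-2-en-1-yl)benzaldehyde
Product: 9 2-hydroxy-4,6-bis(methoxymethoxy)-3-(3-methylbut-2-en-1-yl)benzaldehyde
Conditions: MOMCl (2.1 equiv), i-Pr2NEt, CH2Cl2, 0 °C
Reagents that add atoms: chloromethyl methyl ether (MOMCl), COCCl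
Why: Selective MOM protection, in which the para 4-OH and the less hindered ortho 6-OH react while the 2-OH, hydrogen-bonded to the formyl oxygen and flanked by the prenyl group, should stay free, as known for 3-prenylated acylphloroglucinols.

Step 7
Reactants: 9 2-hydroxy-4,6-bis(methoxymethoxy)-3-(3-methylbut-2-en-1-yl)benzaldehyde; 6 rac-2-chloro-1-[2-methoxy-4-(methoxymethoxy)-5-(2-methylbut-3-en-2-yl)phenyl]ethan-1-ol
Product: 10 rac-2-{2-chloro-1-[2-methoxy-4-(methoxymethoxy)-5-(2-methylbut-3-en-2-yl)phenyl]ethoxy}-4,6-bis(methoxymethoxy)-3-(3-methylbut-2-en-1-yl)benzaldehyde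
Conditions: PPh3, DIAD, toluene, 0 °C to rt
Reagents that add atoms: none
Why: Mitsunobu etherification, in which the acidic salicylaldehyde-type phenol displaces the oxyphosphonium salt of the secondary benzylic alcohol and thereby fixes O1 next to the prenyl group (8-prenyl regiochemistry), loss of configuration being irrelevant because this centre is racemic and is erased in the next step.

Step 8
Reactants: 10 rac-2-{2-chloro-1-[2-methoxy-4-(methoxymethoxy)-5-(2-methylbut-3-en-2-yl)phenyl]ethoxy}-4,6-bis(methoxymethoxy)-3-(3-methylbut-2-en-1-yl)benzaldehyde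
Product: 11 2-({1-[2-methoxy-4-(methoxymethoxy)-5-(2-methylbut-3-en-2-yl)phenyl]ethenyl}oxy)-4,6-bis(methoxymethoxy)-3-(3-methylbut-2-en-1-yl)benzaldehyde (achiral)
Conditions: t-BuOK, THF, 0 °C to rt
Reagents that add atoms: none
Why: E2 dehydrochlorination (the classical 2-haloethyl aryl ether to aryl vinyl ether route) removes the benzylic, α-oxygenated C2–H and the primary chloride, the aldehyde being non-enolisable and the MOM ethers base-stable.

Step 9
Reactants: 11 2-({1-[2-methoxy-4-(methoxymethoxy)-5-(2-methylbut-3-en-2-yl)phenyl]ethenyl}oxy)-4,6-bis(methoxymethoxy)-3-(3-methylbut-2-en-1-yl)benzaldehyde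
Product: 12 (2S)-2-[2-methoxy-4-(methoxymethoxy)-5-(2-methylbut-3-en-2-yl)phenyl]-5,7-bis(methoxymethoxy)-8-(3-methylbut-2-en-1-yl)chroman-4-one
Conditions: [Rh(cod)Cl]2 (2.5 mol %), DTBM-SEGPHOS (5 mol %, the enantiomer that delivers (2S)-12), NaBArF4 (5 mol %), 4 Å MS, 1,4-dioxane, 80 °C
Reagents that add atoms: none
Why: Proposed new method: the cationic Rh(I)–bisphosphine binds the C2=C3 π bond of 11, adds oxidatively into the neighbouring formyl C4–H bond, transfers the hydride to C2 so that Rh ends on the unhindered C3, and C3–C4 reductive elimination from the seven-membered acyl–alkyl rhodacycle releases ring C. The closest known reaction type is the Rh-catalysed enantioselective endo hydroacylation of 1,1-disubstituted alkenes, shown on ortho-allylbenzaldehydes (six-ring, 3-substituted tetralones) and on α-substituted N-vinylindole-2-carbaldehydes (heteroatom directly on the alkene, acyl to the terminal CH2), and what is new is an α-arylvinyl aryl ether with O1 on the alkene closing to a chroman-4-one. The pyranone ring closes in a formal 6-endo-trig mode. C2 is the only new stereocentre and is set by the C2-symmetric ligand, whose quadrants distinguish the two alkene faces through the different demands of ring B and the O1-aryl group at the hydride-transfer stage. The step needs 6-endo over 5-exo regioselectivity (the latter would give a 2-methyl-2-arylbenzofuranone), secured by the full substitution of C2 that disfavours a tertiary Rh–alkyl, and chemoselectivity over the C8 prenyl group (meta to the formyl carbon, trisubstituted) and the neopentyl-type vinyl group on ring B, neither of which can reach the acyl–Rh centre in a small ring, while β-aryloxide loss is held back because Rh–C3–C2–O1 is an endocyclic dihedral that cannot become syn-coplanar. The reaction is a base-free isomerisation, so retro-oxa-Michael opening, which would racemise C2 and scramble 6- and 8-prenyl isomers, has no channel.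

Step 10
Reactants: 12 (2S)-2-[2-methoxy-4-(methoxymethoxy)-5-(2-methylbut-3-en-2-yl)phenyl]-5,7-bis(methoxymethoxy)-8-(3-methylbut-2-en-1-yl)chroman-4-one
Product: 13 (2S)-5,7-dihydroxy-2-[4-hydroxy-2-methoxy-5-(2-methylbut-3-en-2-yl)phenyl]-8-(3-methylbut-2-en-1-yl)chroman-4-one (target)
Conditions: HCl (cat.), MeOH, 35 °C
Reagents that add atoms: none
Why: Acid-catalysed acetal exchange (MOM cleavage by methanolysis), precedented on prenylated flavanones and chalcones, should free the three phenols under conditions too mild for chroman formation from the ortho-prenyl phenol or for ionisation of the C2–O1 bond, so the (2S) centre is kept.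

**Compound list**
1 | 4-hydroxy-2-methoxybenzaldehyde | COc1cc(O)ccc1C=O | starting material
2 | 2-methoxy-4-[(3-methylbut-2-en-1-yl)oxy]benzaldehyde | COc1cc(OCC=C(C)C)ccc1C=O | intermediate
3 | 4-formyl-3-methoxy-6-(2-methylbut-3-en-2-yl)cyclohexa-2,4-dien-1-one (racemic ortho-dienone, not isolated) | O=CC1=CC(C(C)(C)C=C)C(=O)C=C1OC | intermediate
4 | 4-hydroxy-2-methoxy-5-(2-methylbut-3-en-2-yl)benzaldehyde | C=CC(C)(C)c1cc(C=O)c(OC)cc1O | intermediate
5 | 2-methoxy-4-(methoxymethoxy)-5-(2-methylbut-3-en-2-yl)benzaldehyde | C=CC(C)(C)c1cc(C=O)c(OC)cc1OCOC | intermediate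
6 | rac-2-chloro-1-[2-methoxy-4-(methoxymethoxy)-5-(2-methylbut-3-en-2-yl)phenyl]ethan-1-ol | C=CC(C)(C)c1cc(C(O)CCl)c(OC)cc1OCOC | intermediate
7 | 2,4,6-trihydroxybenzaldehyde | O=Cc1c(O)cc(O)cc1O | starting material
8 | 2,4,6-trihydroxy-3-(3-methylbut-2-en-1-yl)benzaldehyde | CC(C)=CCc1c(O)cc(O)c(C=O)c1O | intermediate
9 | 2-hydroxy-4,6-bis(methoxymethoxy)-3-(3-methylbut-2-en-1-yl)benzaldehyde | CC(C)=CCc1c(O)c(C=O)c(OCOC)cc1OCOC | intermediate
10 | rac-β-chloro ether (2-{2-chloro-1-arylethoxy}benzaldehyde of step 7) | C=CC(C)(C)c1cc(C(CCl)Oc2c(C=O)c(OCOC)cc(OCOC)c2CC=C(C)C)c(OC)cc1OCOC | intermediate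
11 | 2-(1-arylvinyloxy)benzaldehyde of step 8 (achiral) | C=CC(C)(C)c1cc(C(=C)Oc2c(C=O)c(OCOC)cc(OCOC)c2CC=C(C)C)c(OC)cc1OCOC | intermediate
12 | (2S)-tri-O-MOM flavanone | C=CC(C)(C)c1cc([C@@H]2CC(=O)c3c(OCOC)cc(OCOC)c(CC=C(C)C)c3O2)c(OC)cc1OCOC | intermediate
13 | (2S)-5,7-dihydroxy-2-[4-hydroxy-2-methoxy-5-(2-methylbut-3-en-2-yl)phenyl]-8-(3-methylbut-2-en-1-yl)chroman-4-one | C=CC(C)(C)c1cc([C@@H]2CC(=O)c3c(O)cc(O)c(CC=C(C)C)c3O2)c(OC)cc1O | target

Total step count: 10. Longest linear sequence: 8 (steps 1–4, then 7–10).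

**Steps most likely to fail**

1. Step 9.
- What may go wrong: decarbonylation of the hindered, electron-rich acyl–Rh hydride; Lewis-acid (Prins-type) attack of the enol ether on the aldehyde; hydrolysis of the enol ether by adventitious water; insertion in the 5-exo sense; poor facial discrimination.
- Fallback (known chemistry): it sets out from 9 and 5 and comes back at 12.
- Phenol aldehyde 9 takes up excess MeMgBr (THF, 0 °C) to give 2-(1-hydroxyethyl)-3,5-bis(methoxymethoxy)-6-prenylphenol F1.
- MnO2 oxidation gives 2-hydroxy-4,6-bis(methoxymethoxy)-3-prenylacetophenone F2.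
- Claisen–Schmidt condensation with aldehyde 5 (KOH, EtOH, rt) gives the (E)-2'-hydroxychalcone F3.
- NaOAc in refluxing EtOH closes O1–C2 by oxa-Michael addition to the racemic tri-O-MOM flavanone F4.
- Kinetic resolution by Noyori asymmetric transfer hydrogenation (the Ru–TsDPEN antipode that consumes the 2R ketone, HCO2H/Et3N) turns the (2R) enantiomer into the (2R,4R)-cis-flavan-4-ol F5 and leaves (2S)-12, which is separated by chromatography.

2. Step 7.
- What may go wrong: slow substitution at a hindered secondary benzylic carbon by a doubly ortho-substituted, hydrogen-bonded phenol; ionisation of the oxyphosphonium salt followed by C-alkylation of ring A or capture by the hydrazide.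
- Fallback: it sets out from 5 and 9 and comes back at 11. It builds O1–C2 as an ester and makes C2=C3 by carbonyl methylenation.
- Pinnick oxidation of 5 gives 2-methoxy-4-(methoxymethoxy)-5-(2-methylbut-3-en-2-yl)benzoic acid F6.
- NaBH4 reduces 9 to the salicyl alcohol F7.
- TBSCl/imidazole silylates the primary hydroxyl to give the benzylic TBS ether F8.
- EDC/DMAP coupling of F6 with F8 gives the aryl ester F9.
- Petasis methylenation (Cp2TiMe2, toluene, 70 °C) gives the α-aryloxystyrene F10.
- TBAF frees the benzylic alcohol F11, and MnO2 oxidation gives 11.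

3. Step 5.
- What may go wrong: over-alkylation, O-alkylation and dearomatising gem-diprenylation of the very electron-rich ring.
- Fallback: it sets out from 7 and comes back at 9. It delivers the prenyl group by a sigmatropic shift from the oxygen that must end up free, which also removes any doubt about the site selectivity of step 6.
- Bis-MOM protection of 7 gives 2-hydroxy-4,6-bis(methoxymethoxy)benzaldehyde F12.
- O-alkylation with 3-chloro-3-methylbut-1-yne (DBU, cat. CuCl2, MeCN) gives the 1,1-dimethylpropargyl ether F13.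
- Lindlar semihydrogenation gives the 1,1-dimethylallyl ether F14.
- Aromatic Claisen rearrangement (toluene, 110 °C) moves the allyl unit with inversion to the only free ortho position and regenerates the 2-OH, giving 9.

**Further compounds**
F1 | step 9 | 2-(1-hydroxyethyl)-3,5-bis(methoxymethoxy)-6-(3-methylbut-2-en-1-yl)phenol (racemic) | CC(C)=CCc1c(O)c(C(C)O)c(OCOC)cc1OCOC
F2 | step 9 | 1-[2-hydroxy-4,6-bis(methoxymethoxy)-3-(3-methylbut-2-en-1-yl)phenyl]ethan-1-one | CC(C)=CCc1c(O)c(C(C)=O)c(OCOC)cc1OCOC
F3 | step 9 | (E)-2'-hydroxychalcone from F2 and 5 | C=CC(C)(C)c1cc(/C=C/C(=O)c2c(O)c(CC=C(C)C)c(OCOC)cc2OCOC)c(OC)cc1OCOC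
F4 | step 9 | racemic tri-O-MOM flavanone | C=CC(C)(C)c1cc(C2CC(=O)c3c(OCOC)cc(OCOC)c(CC=C(C)C)c3O2)c(OC)cc1OCOC
F5 | step 9 | (2R,4R)-cis-flavan-4-ol from the unwanted enantiomer | C=CC(C)(C)c1cc([C@H]2C[C@@H](O)c3c(OCOC)cc(OCOC)c(CC=C(C)C)c3O2)c(OC)cc1OCOC
F6 | step 7 | 2-methoxy-4-(methoxymethoxy)-5-(2-methylbut-3-en-2-yl)benzoic acid | C=CC(C)(C)c1cc(C(=O)O)c(OC)cc1OCOC
F7 | step 7 | 2-(hydroxymethyl)-3,5-bis(methoxymethoxy)-6-(3-methylbut-2-en-1-yl)phenol | CC(C)=CCc1c(O)c(CO)c(OCOC)cc1OCOC
F8 | step 7 | 2-{[(tert-butyldimethylsilyl)oxy]methyl}-3,5-bis(methoxymethoxy)-6-(3-methylbut-2-en-1-yl)phenol | CC(C)=CCc1c(O)c(CO[Si](C)(C)C(C)(C)C)c(OCOC)cc1OCOC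
F9 | step 7 | aryl ester of F6 with F8 | C=CC(C)(C)c1cc(C(=O)Oc2c(CO[Si](C)(C)C(C)(C)C)c(OCOC)cc(OCOC)c2CC=C(C)C)c(OC)cc1OCOC
F10 | step 7 | α-aryloxystyrene with benzylic OTBS | C=CC(C)(C)c1cc(C(=C)Oc2c(CO[Si](C)(C)C(C)(C)C)c(OCOC)cc(OCOC)c2CC=C(C)C)c(OC)cc1OCOC
F11 | step 7 | α-aryloxystyrene with free benzylic alcohol | C=CC(C)(C)c1cc(C(=C)Oc2c(CO)c(OCOC)cc(OCOC)c2CC=C(C)C)c(OC)cc1OCOC
F12 | step 5 | 2-hydroxy-4,6-bis(methoxymethoxy)benzaldehyde | O=Cc1c(O)cc(OCOC)cc1OCOC
F13 | step 5 | 2,4-bis(methoxymethoxy)-6-[(2-methylbut-3-yn-2-yl)oxy]benzaldehyde | C#CC(C)(C)Oc1cc(OCOC)cc(OCOC)c1C=O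
F14 | step 5 | 2,4-bis(methoxymethoxy)-6-[(2-methylbut-3-en-2-yl)oxy]benzaldehyde | C=CC(C)(C)Oc1cc(OCOC)cc(OCOC)c1C=O
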